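The benzene ring is not bought but built last. With the ring numbered C1 (side chain), C2 (OH), C3 (OMe), C4 (Me), C5 (OH), C6 (H), the feature exploited is the 1,3-diene C6=C1–C7=C14 hidden in the styrene. Ring atom C1 carries C7, and C7 carries the terminal methylene C14. This unit is traced back to an alkyne C1≡C7 and a vinyl ketone C5(=O)–C6H=CH2. One enyne metathesis forms C1=C6 and C7=C14, closes ring C1–C6 and, after enolization, delivers the hydroquinone with its two oxygens differentiated. The precursor is an open-chain dienynone whose tetronate-derived C3=C4 enol ether holds C2 and C5 cis and whose C8 carbinol is already S.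

Key step: step 11

Chain numbering: C7 (bears methylene C14), C8 (ester carbinol), C9, C10=C11 (prenyl alkene).
Remark on descriptors: in every open-chain intermediate the C3=C4 bond is E by the CIP rules. On C3 the methoxy oxygen outranks C2, and on C4 the carbonyl carbon outranks CH3. C2 and C5 are nevertheless cis to each other, as ring closure requires.
Remark on C2: it is formed without control and carried as both epimers, because it becomes an sp2 ring carbon in step 11.
Assumption: step 3 follows the usual sense of induction for alkyl alkynyl ketones, (S,S)-catalyst to (S)-alcohol.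

Step 1
Reactants: 1 4-methylpent-3-enoic acid
Product: 3 N-methoxy-N,4-dimethylpent-3-enamide, via acyl imidazolide 2 (not isolated)
Conditions: CDI, CH2Cl2, rt; then MeNH(OMe)·HCl, rt
Reagents that add atoms: 1,1'-carbonyldiimidazole, O=C(n1ccnc1)n1ccnc1 (imidazolyl group, held in 2 only); N,O-dimethylhydroxylamine hydrochloride, CNOC.Cl
Why: Weinreb amide formation through the acyl imidazolide runs under near-neutral conditions, so the trisubstituted β,γ-alkene, which gains little by moving into conjugation, stays where it is.

Step 2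
Reactants: 3 N-methoxy-N,4-dimethylpent-3-enamide; 4 trimethylsilylacetylene
Product: 7 6-methyl-1-(trimethylsilyl)hept-5-en-1-yn-3-one, via lithium trimethylsilylacetylide 5 (not isolated), via tetrahedral lithium adduct 6 (not isolated)
Conditions: 4, n-BuLi, THF, −78 °C; add 3, −78 to −20 °C; AcOH in THF, −78 °C
Reagents that add atoms: n-butyllithium, [Li]CCCC (lithium, held in 5 and 6 only)
Why: Weinreb ketone synthesis: the weakly basic acetylide 5 adds once, the N-methoxy chelate 6 blocks a second addition, and the cold acetic acid quench releases the β,γ-unsaturated ynone without exposing its acidic C9 methylene to base.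

Step 3
Reactants: 7 6-methyl-1-(trimethylsilyl)hept-5-en-1-yn-3-one
Product: 8 (S)-6-methyl-1-(trimethylsilyl)hept-5-en-1-yn-3-ol
Conditions: Ru(p-cymene)[(S,S)-TsNCHPhCHPhNH] (2 mol %, preformed, base-free), i-PrOH, rt
Reagents that add atoms: none
Why: Noyori asymmetric transfer hydrogenation of an alkynyl ketone: the (S,S)-diamine complex transfers hydride and proton to the carbonyl face that puts the alkyne beside the arene ligand, which sets C8 as S as it does for other alkyl alkynyl ketones, and the base-free medium leaves the C9 methylene, the alkyne and the prenyl alkene unchanged.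

Step 4
Reactants: 8 (S)-6-methyl-1-(trimethylsilyl)hept-5-en-1-yn-3-ol
Product: 9 (S)-6-methyl-3-(triethylsilyloxy)-1-(trimethylsilyl)hept-5-en-1-yne
Conditions: TESCl, imidazole, CH2Cl2, 0 °C
Reagents that add atoms: chlorotriethylsilane, CC[Si](CC)(CC)Cl
Why: Routine silylation of a secondary alcohol, with triethylsilyl chosen because mild acid will later remove it in the presence of aryl tert-butyldimethylsilyl ethers.

Step 5
Reactants: 9 (S)-6-methyl-3-(triethylsilyloxy)-1-(trimethylsilyl)hept-5-en-1-yne
Product: 10 (S)-6-methyl-3-(triethylsilyloxy)hept-5-en-1-yne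
Conditions: K2CO3 (0.2 equiv), MeOH, 0 °C to rt
Reagents that add atoms: none
Why: Protiodesilylation of an alkynylsilane: methoxide attacks the unhindered C(sp)-bound SiMe3 group far faster than the secondary O-SiEt3 group, and C8 is not involved.

Step 6
Reactants: 11 4-hydroxy-3-methylfuran-2(5H)-one (3-methyltetronic acid)
Product: 12 4-methoxy-3-methylfuran-2(5H)-one
Conditions: Me2SO4, K2CO3, acetone, reflux
Reagents that add atoms: dimethyl sulfate, COS(=O)(=O)OC
Why: O-Alkylation of the vinylogous acid by a hard methylating agent gives the 4-methoxybutenolide, whose ring locks the lactone carbonyl (future C5) and the ring CH2 (future C2) cis across the future C3=C4 bond.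

Step 7
Reactants: 12 4-methoxy-3-methylfuran-2(5H)-one
Product: 13 (E)-4-hydroxy-N,3-dimethoxy-N,2-dimethylbut-2-enamide
Conditions: MeNH(OMe)·HCl, AlMe3, CH2Cl2, 0 °C to rt; aq potassium sodium tartrate, 0 °C
Reagents that add atoms: N,O-dimethylhydroxylamine hydrochloride, CNOC.Cl
Why: Weinreb aminolysis of a lactone: the aluminium amide binds the lactone carbonyl oxygen and hands its nitrogen to that carbon (acyl-oxygen cleavage) rather than to the fully substituted methoxy-bearing carbon, the alkene geometry is carried over from the ring, and crude 13 is oxidized the same day because it can reclose to 12.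

Step 8
Reactants: 13 (E)-4-hydroxy-N,3-dimethoxy-N,2-dimethylbut-2-enamide
Product: 14 (E)-N,3-dimethoxy-N,2-dimethyl-4-oxobut-2-enamide
Conditions: Dess–Martin periodinane, NaHCO3, CH2Cl2, 0 °C to rt
Reagents that add atoms: none
Why: Dess–Martin oxidation of a primary allylic alcohol is fast under bicarbonate buffering, spares enol ether and amide, and removes the hydroxyl group that could relactonize.

Step 9
Reactants: 10 (S)-6-methyl-3-(triethylsilyloxy)hept-5-en-1-yne; 14 (E)-N,3-dimethoxy-N,2-dimethyl-4-oxobut-2-enamide
Product: 17 (2E,7S)-4-(tert-butyldimethylsilyloxy)-N,3-dimethoxy-N,2,10-trimethyl-7-(triethylsilyloxy)undeca-2,9-dien-5-ynamide (both epimers at the silyloxy carbon C2 of the target numbering), via lithium acetylide 15 (not isolated), via lithium alkoxide 16 (not isolated)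
Conditions: 10, n-BuLi, THF, −78 °C; add 14, −78 °C; then TBSOTf, 2,6-lutidine, −78 to −40 °C
Reagents that add atoms: n-butyllithium, [Li]CCCC (lithium, held in 15 and 16 only); tert-butyldimethylsilyl trifluoromethanesulfonate, CC(C)(C)[Si](C)(C)OS(=O)(=O)C(F)(F)F
Why: 1,2-Addition of a lithium acetylide to an aldehyde is much faster at −78 °C than attack on the Weinreb amide, silylation of alkoxide 16 in the same flask forestalls its cyclization onto the cis amide, and the new C2 centre is formed without control, which is harmless because it is erased in step 11.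

Step 10
Reactants: 17 (2E,7S)-4-(tert-butyldimethylsilyloxy)-N,3-dimethoxy-N,2,10-trimethyl-7-(triethylsilyloxy)undeca-2,9-dien-5-ynamide
Product: 19 (4E,9S)-6-(tert-butyldimethylsilyloxy)-5-methoxy-4,12-dimethyl-9-(triethylsilyloxy)trideca-1,4,11-trien-7-yn-3-one (both C2 epimers), via magnesium chelate 18 (not isolated)
Conditions: CH2=CHMgBr (3 equiv), THF, −20 to 0 °C; inverse quench into cold 10 % aq citric acid/Et2O; used at once
Reagents that add atoms: vinylmagnesium bromide, C=C[Mg]Br
Why: Weinreb ketone synthesis: chelate 18 persists until the quench so that only one vinyl group is taken up, and pouring into cold citric acid protonates the released N,O-dimethylhydroxylamine before it can add to the new vinyl ketone while both silyl ethers and the vinylogous ester survive the brief contact.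

Step 11
Reactants: 19 (4E,9S)-6-(tert-butyldimethylsilyloxy)-5-methoxy-4,12-dimethyl-9-(triethylsilyloxy)trideca-1,4,11-trien-7-yn-3-one
Product: 21 4-(tert-butyldimethylsilyloxy)-3-methoxy-2-methyl-5-[(3S)-6-methyl-3-(triethylsilyloxy)hepta-1,5-dien-2-yl]phenol, via cyclohexadienone 20 (not isolated)
Conditions: RuCl2(SIMes)(=CH-C6H4-2-O-i-Pr) (second-generation Hoveyda–Grubbs catalyst, SIMes = 1,3-dimesitylimidazolidin-2-ylidene, 10 mol %), ethylene (1 atm), toluene (5 mM), 60 °C; then SiO2, CH2Cl2, rt
Reagents that add atoms: ethylene, C=C (feeds the methylidene pool that places C14 on C7; the same amount of ethylene is given back)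
Why: The ruthenium methylidene made from catalyst and ethylene adds across the C1≡C7 alkyne, leaving its CH2 on C7 (the future C14) and the metal on C1, and the resulting vinylcarbene engages the vinyl ketone C6=CH2 by [2+2] cycloaddition and cycloreversion, which forms C1=C6 and returns the methylidene; should the methylidene add in the opposite sense, ethylene turns the C7 carbene over and the C1 methylene so formed can still close onto the vinyl ketone to the same ring. The closest known reaction type is ring-closing enyne metathesis of 1,4-dien-7-yn-3-ones with tautomerization to 3-vinylphenols, supported by ethylene–alkyne cross metathesis of alkynes that carry oxygen on both propargylic carbons. Ring C1–C6 closes in the exo mode of a 1,7-enyne, so that only C1 of the alkyne becomes a ring atom and C7 stays outside with its new methylene. No stereocentre is created: the C2 epimers converge when dienone 20 loses its doubly vinylogous C2–H and enolizes to the phenol (silica completes this), which also makes the sequence irreversible, and C8 is not touched. The step needs reaction at the alkyne and the vinyl ketone only, and this is secured by the cis placement of C2 and C5 on the inert tetrasubstituted C3=C4 enol ether, which holds C6 next to the C1 carbene, while the trisubstituted C10=C11 alkene is attacked far more slowly and could close only to a cyclobutene (from C7) or, with expulsion of an isopropylidene carbene, to a methylenecyclopentene (from C1). The phosphine-free catalyst is chosen because free PCy3 adds to vinyl ketones and shortens catalyst life.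

Step 12
Reactants: 21 4-(tert-butyldimethylsilyloxy)-3-methoxy-2-methyl-5-[(3S)-6-methyl-3-(triethylsilyloxy)hepta-1,5-dien-2-yl]phenol
Product: 22 (3S)-2-[2,5-bis(tert-butyldimethylsilyloxy)-3-methoxy-4-methylphenyl]-6-methyl-3-(triethylsilyloxy)hepta-1,5-diene
Conditions: TBSCl, imidazole, DMF, rt
Reagents that add atoms: tert-butylchlorodimethylsilane, CC(C)(C)[Si](C)(C)Cl
Why: Silylation of the only free hydroxyl group (phenol silyl ether formation) masks C5–OH so that the later acylation can take place only at C8.

Step 13
Reactants: 22 (3S)-2-[2,5-bis(tert-butyldimethylsilyloxy)-3-methoxy-4-methylphenyl]-6-methyl-3-(triethylsilyloxy)hepta-1,5-diene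
Product: 23 (3S)-2-[2,5-bis(tert-butyldimethylsilyloxy)-3-methoxy-4-methylphenyl]-6-methylhepta-1,5-dien-3-ol
Conditions: PPTS (0.2 equiv), MeOH/CH2Cl2 1:1, 0 °C to rt
Reagents that add atoms: none
Why: Acid-catalysed methanolysis separates the alkyl triethylsilyl ether from the two aryl tert-butyldimethylsilyl ethers, which are far more stable to mild acid, and PPTS is too weak to ionize the allylic C8–O bond, so the S configuration is kept.

Step 14
Reactants: 23 (3S)-2-[2,5-bis(tert-butyldimethylsilyloxy)-3-methoxy-4-methylphenyl]-6-methylhepta-1,5-dien-3-ol; 24 angelic acid [(Z)-2-methylbut-2-enoic acid]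
Product: 26 (3S)-2-[2,5-bis(tert-butyldimethylsilyloxy)-3-methoxy-4-methylphenyl]-6-methylhepta-1,5-dien-3-yl (Z)-2-methylbut-2-enoate, via mixed anhydride 25 (not isolated)
Conditions: 24, 2,4,6-Cl3C6H2COCl, Et3N, toluene, rt; then 23, 80 °C (no DMAP)
Reagents that add atoms: 2,4,6-trichlorobenzoyl chloride, O=C(Cl)c1c(Cl)cc(Cl)cc1Cl (aroyl group, held in 25 only)
Why: Yamaguchi-type esterification run without a nucleophilic catalyst: the alcohol attacks the unhindered angeloyl carbonyl of 25, nothing is present that could add reversibly to the Z-enoate and turn it into the tiglate, and O-acylation leaves the C8–O bond and its configuration intact.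

Step 15
Reactants: 26 (3S)-2-[2,5-bis(tert-butyldimethylsilyloxy)-3-methoxy-4-methylphenyl]-6-methylhepta-1,5-dien-3-yl (Z)-2-methylbut-2-enoate
Product: 27 (3S)-2-(2,5-dihydroxy-3-methoxy-4-methylphenyl)-6-methylhepta-1,5-dien-3-yl (Z)-2-methylbut-2-enoate (CNP0248710.1)
Conditions: TBAF/AcOH (1:1, 2.5 equiv), THF, 0 °C, argon
Reagents that add atoms: none
Why: Fluoride desilylation cleaves aryl silyl ethers rapidly, and the acetic acid buffer keeps the liberated phenols protonated so that acyl migration, allylic displacement of the angelate and air oxidation to the quinone are held back.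

Compound list
1 | 4-methylpent-3-enoic acid | CC(C)=CCC(=O)O | starting material
2 | 1-(4-methylpent-3-enoyl)imidazole | CC(C)=CCC(=O)n1ccnc1 | intermediate
3 | N-methoxy-N,4-dimethylpent-3-enamide | CC(C)=CCC(=O)N(C)OC | intermediate
4 | trimethylsilylacetylene | C#C[Si](C)(C)C | starting material
5 | lithium trimethylsilylacetylide | [Li]C#C[Si](C)(C)C | intermediate
6 | lithium 3-[methoxy(methyl)amino]-6-methyl-1-(trimethylsilyl)hept-5-en-1-yn-3-olate | CC(C)=CCC(O[Li])(C#C[Si](C)(C)C)N(C)OC | intermediate
7 | 6-methyl-1-(trimethylsilyl)hept-5-en-1-yn-3-one | CC(C)=CCC(=O)C#C[Si](C)(C)C | intermediate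
8 | (S)-6-methyl-1-(trimethylsilyl)hept-5-en-1-yn-3-ol | C[Si](C)(C)C#C[C@H](CC=C(C)C)O | intermediate
9 | (S)-6-methyl-3-(triethylsilyloxy)-1-(trimethylsilyl)hept-5-en-1-yne | C[Si](C)(C)C#C[C@H](CC=C(C)C)O[Si](CC)(CC)CC | intermediate
10 | (S)-6-methyl-3-(triethylsilyloxy)hept-5-en-1-yne | C#C[C@H](CC=C(C)C)O[Si](CC)(CC)CC | intermediate
11 | 4-hydroxy-3-methylfuran-2(5H)-one | CC1=C(O)COC1=O | starting material
12 | 4-methoxy-3-methylfuran-2(5H)-one | CC1=C(OC)COC1=O | intermediate
13 | (E)-4-hydroxy-N,3-dimethoxy-N,2-dimethylbut-2-enamide | CON(C)C(=O)/C(C)=C(/OC)CO | intermediate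
14 | (E)-N,3-dimethoxy-N,2-dimethyl-4-oxobut-2-enamide | CON(C)C(=O)/C(C)=C(/OC)C=O | intermediate
15 | lithium acetylide of 10 | [Li]C#C[C@H](CC=C(C)C)O[Si](CC)(CC)CC | intermediate
16 | lithium alkoxide from 15 and 14 (C2–OLi, both epimers) | CON(C)C(=O)/C(C)=C(/OC)C(O[Li])C#C[C@H](CC=C(C)C)O[Si](CC)(CC)CC | intermediate
17 | (2E,7S)-4-(tert-butyldimethylsilyloxy)-N,3-dimethoxy-N,2,10-trimethyl-7-(triethylsilyloxy)undeca-2,9-dien-5-ynamide | CON(C)C(=O)/C(C)=C(/OC)C(O[Si](C)(C)C(C)(C)C)C#C[C@H](CC=C(C)C)O[Si](CC)(CC)CC | intermediate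
18 | bromomagnesium chelate from 17 and vinylmagnesium bromide | C=CC(O[Mg]Br)(N(C)OC)/C(C)=C(/OC)C(O[Si](C)(C)C(C)(C)C)C#C[C@H](CC=C(C)C)O[Si](CC)(CC)CC | intermediate
19 | (4E,9S)-6-(tert-butyldimethylsilyloxy)-5-methoxy-4,12-dimethyl-9-(triethylsilyloxy)trideca-1,4,11-trien-7-yn-3-one | C=CC(=O)/C(C)=C(/OC)C(O[Si](C)(C)C(C)(C)C)C#C[C@H](CC=C(C)C)O[Si](CC)(CC)CC | intermediate
20 | 4-(tert-butyldimethylsilyloxy)-3-methoxy-2-methyl-5-[(3S)-6-methyl-3-(triethylsilyloxy)hepta-1,5-dien-2-yl]cyclohexa-2,5-dien-1-one | C=C(C1=CC(=O)C(C)=C(OC)C1O[Si](C)(C)C(C)(C)C)[C@H](CC=C(C)C)O[Si](CC)(CC)CC | intermediate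
21 | 4-(tert-butyldimethylsilyloxy)-3-methoxy-2-methyl-5-[(3S)-6-methyl-3-(triethylsilyloxy)hepta-1,5-dien-2-yl]phenol | C=C(c1cc(O)c(C)c(OC)c1O[Si](C)(C)C(C)(C)C)[C@H](CC=C(C)C)O[Si](CC)(CC)CC | intermediate
22 | (3S)-2-[2,5-bis(tert-butyldimethylsilyloxy)-3-methoxy-4-methylphenyl]-6-methyl-3-(triethylsilyloxy)hepta-1,5-diene | C=C(c1cc(O[Si](C)(C)C(C)(C)C)c(C)c(OC)c1O[Si](C)(C)C(C)(C)C)[C@H](CC=C(C)C)O[Si](CC)(CC)CC | intermediate
23 | (3S)-2-[2,5-bis(tert-butyldimethylsilyloxy)-3-methoxy-4-methylphenyl]-6-methylhepta-1,5-dien-3-ol | C=C(c1cc(O[Si](C)(C)C(C)(C)C)c(C)c(OC)c1O[Si](C)(C)C(C)(C)C)[C@H](CC=C(C)C)O | intermediate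
24 | angelic acid, (Z)-2-methylbut-2-enoic acid | C/C=C(/C)C(=O)O | starting material
25 | (Z)-2-methylbut-2-enoic 2,4,6-trichlorobenzoic anhydride | C/C=C(/C)C(=O)OC(=O)c1c(Cl)cc(Cl)cc1Cl | intermediate
26 | (3S)-2-[2,5-bis(tert-butyldimethylsilyloxy)-3-methoxy-4-methylphenyl]-6-methylhepta-1,5-dien-3-yl (Z)-2-methylbut-2-enoate | C=C(c1cc(O[Si](C)(C)C(C)(C)C)c(C)c(OC)c1O[Si](C)(C)C(C)(C)C)[C@H](CC=C(C)C)OC(=O)/C(C)=C\C | intermediate
27 | (3S)-2-(2,5-dihydroxy-3-methoxy-4-methylphenyl)-6-methylhepta-1,5-dien-3-yl (Z)-2-methylbut-2-enoate | C=C(c1cc(O)c(C)c(OC)c1O)[C@H](CC=C(C)C)OC(=O)/C(C)=C\C | target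

Total step count: 15.
Longest linear sequence: 12 steps (steps 1–5, then 9–15).

Steps most likely to fail

1. Step 11. The methylidene may take up the alkyne too slowly, because both propargylic carbons are branched and silylated. Catalyst decay, ethenolysis of the prenyl alkene or oligomerization of the vinyl ketone could then overtake ring closure. The fallback sets out from 17 and comes back at 21, and it splits the two bond formations between two substrates. Amide 17 has no vinyl ketone and tolerates forcing. It would be treated with ethylene (3–5 bar) and RuCl2(CHPh)(PCy3)(SIMes) (second-generation Grubbs catalyst) in toluene at 80 °C, and this alkyne–ethylene cross metathesis should give the 2,3-disubstituted butadiene amide F1. CH2=CHMgBr under the conditions of step 10 would convert it into the tetraenone F2. Ring-closing olefin metathesis between the C1 methylene and the vinyl ketone with RuCl2(SIMes)(=CH-C6H4-2-O-i-Pr) in dilute toluene, with loss of ethylene, would lead through dienone 20 to phenol 21. This is the known trienone-to-phenol closure.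

2. Step 10. Addition to the amide carbonyl may be sluggish, since it is flanked by the C4 methyl group and the cis C2 branch. Competing processes are loss of formaldehyde from the N-methoxy group, deprotonation at C2, and conjugate addition of the released amine. The fallback sets out from 17 and comes back at 19, and it reaches the ketone by reduction, addition and oxidation. i-Bu2AlH in THF at −78 °C would reduce the amide to the enal F3, since hydride is small enough for the hindered carbonyl. CH2=CHMgBr at −78 °C would add to give the dienynol F4 as a mixture of epimers, which is handled without acid. MnO2 in CH2Cl2 would then oxidize the doubly allylic alcohol to 19.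

3. Step 7. The aluminium amide may attack the methoxy-bearing carbon of the vinylogous carbonate with loss of methoxide, or the cis hydroxy amide may reclose to the lactone during isolation. The fallback sets out from 12 and comes back at 14 without ever handling the free hydroxy amide. One equivalent of KOH in aqueous MeOH would open the lactone at the carbonyl, as in the saponification of 3-alkoxyacrylates, and evaporation would leave the potassium hydroxy carboxylate F5. TESCl and imidazole in DMF would silylate both oxygens to the silyl ether silyl ester F6. Aqueous NaHCO3 work-up would cleave only the silyl ester and give the silyloxy acid F7, which cannot lactonize. CDI and MeNH(OMe)·HCl, as in step 1, would give the silyloxy Weinreb amide F8. Swern conditions ((COCl)2, DMSO, Et3N, CH2Cl2, −78 to −30 °C), which oxidize primary triethylsilyl ethers directly, would deliver aldehyde 14.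

Further compounds
F1 | step 11 | (2E,7S)-4-(tert-butyldimethylsilyloxy)-N,3-dimethoxy-N,2,10-trimethyl-5,6-dimethylidene-7-(triethylsilyloxy)undeca-2,9-dienamide | CON(C)C(=O)/C(C)=C(/OC)C(O[Si](C)(C)C(C)(C)C)C(=C)C(=C)[C@H](CC=C(C)C)O[Si](CC)(CC)CC
F2 | step 11 | (4E,9S)-6-(tert-butyldimethylsilyloxy)-5-methoxy-4,12-dimethyl-7,8-dimethylidene-9-(triethylsilyloxy)trideca-1,4,11-trien-3-one | C=CC(=O)/C(C)=C(/OC)C(O[Si](C)(C)C(C)(C)C)C(=C)C(=C)[C@H](CC=C(C)C)O[Si](CC)(CC)CC
F3 | step 10 | (2E,7S)-4-(tert-butyldimethylsilyloxy)-3-methoxy-2,10-dimethyl-7-(triethylsilyloxy)undeca-2,9-dien-5-ynal | O=C/C(C)=C(/OC)C(O[Si](C)(C)C(C)(C)C)C#C[C@H](CC=C(C)C)O[Si](CC)(CC)CC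
F4 | step 10 | (4E,9S)-6-(tert-butyldimethylsilyloxy)-5-methoxy-4,12-dimethyl-9-(triethylsilyloxy)trideca-1,4,11-trien-7-yn-3-ol | C=CC(O)/C(C)=C(/OC)C(O[Si](C)(C)C(C)(C)C)C#C[C@H](CC=C(C)C)O[Si](CC)(CC)CC
F5 | step 7 | potassium (E)-4-hydroxy-3-methoxy-2-methylbut-2-enoate | [K+].[O-]C(=O)/C(C)=C(/OC)CO
F6 | step 7 | triethylsilyl (E)-3-methoxy-2-methyl-4-(triethylsilyloxy)but-2-enoate | CC[Si](CC)(CC)OC(=O)/C(C)=C(/OC)CO[Si](CC)(CC)CC
F7 | step 7 | (E)-3-methoxy-2-methyl-4-(triethylsilyloxy)but-2-enoic acid | OC(=O)/C(C)=C(/OC)CO[Si](CC)(CC)CC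
F8 | step 7 | (E)-N,3-dimethoxy-N,2-dimethyl-4-(triethylsilyloxy)but-2-enamide | CON(C)C(=O)/C(C)=C(/OC)CO[Si](CC)(CC)CC
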